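## Structural features

The target is a cis-fused decalin of the eremophilane type. Ring A (C1, C2, C3, C4, C5, C10) is a cyclohexanone with the carbonyl at C2; ring B (C5 to C10) carries the isopropenyl group at C7, an (R)-2-methylbutanoate at C8 and a tiglate at C9. The rings share the C5–C10 bond, with the C5 methyl group and H10 on the same face.

Six stereocentres form an unbroken chain C4–C5–C10–C9–C8–C7. C5 is quaternary, the methyl groups on C4 and C5 are cis, and a seventh centre sits in the 2-methylbutanoyl chain.

Taking the C5 methyl face as β, the isopropenyl group is β and both oxygens are α. The α face is the concave face of the cis-decalin, on the side of the C10–C1 bond, and the axial C9 oxygen lies under ring A.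

The fragile groups are the cis-diol carrying two different esters (acyl migration), the conjugated tiglate, the electron-rich isopropenyl alkene, the enolisable ketone and the α-stereocentre of the 2-methylbutanoate.

The real difficulty is to put two different oxygens on the shielded α face of C8 and C9, next to the C7 centre, in the presence of the more reactive isopropenyl alkene. The vicinal C4/C5 pair is the second problem.

The key step uses the fact that C1 is α to the C2 carbonyl and bonded to C10, whose neighbour C9 needs a substituent on that same α face. A carbenoid at C1 can add across C9=C10 of a ring B diene. This closes ring A and leaves a temporary C1–C9 bond in a vinylcyclopropane, which directs the C7 substituent to the opposite face.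

The same C2 carbonyl ends 1,3-diaxial to C9 and is used again to hand an oxygen to the α face.

## Logic of the disconnections

31 is cut at the C9–O acyl bond to 28 and 29. The shielded axial hydroxyl is acylated last, so that the ester already on C8 sits in the more stable position and has no reason to migrate. The gain is the loss of one acyl group. The forward step must acylate a hindered secondary alcohol without isomerising the tiglate.

28 is cut at the C8–O acyl bond to 26 and 27. The equatorial C8 hydroxyl is the accessible one of the pair, so the differentiation of the two oxygens is left to sterics. The forward step must stop at the monoester and must not racemise 27.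

26 is traced through 25 to 23: the C8–O bond is cut and the carbonate carbon removed, so the two α oxygens reduce to one epoxide oxygen. The cut is made here because a cis-diol on the concave face cannot be expected from an external cis-dihydroxylation. The forward steps must open the epoxide at C8 from the β face and close again from the α face, so that C8 is inverted twice and the C9–O bond is never broken.

23 is cut at both epoxide C–O bonds to 21. The oxygen is taken from the C2 carbonyl group inside the molecule, which reaches the α face and leaves the isopropenyl alkene alone. The gain is a plain alkene. The demand is an oxidant that exists only at C2.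

21 is cut at the C7–C11 bond, with the C1–C9 bond re-formed, to 18 and 19. An SN2′ opening of the vinylcyclopropane sets C7 anti to the C1–C9 bond. The gain is the loss of one stereocentre and of the side chain. The forward step needs attack at C7 and not at the carbonyl group.

18 is cut at C1–C10 and C1–C9 to 16. This is the key disconnection: it opens ring A and the three-membered ring together and leaves a monocyclic diene with only two stereocentres. The forward step must be site- and face-selective, which the tether from C5 is to enforce.

16 is cut at C1–C2 to 14. The diazo carbon is added to an acid; the acylation must be neutral enough to spare the diene.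

14 is traced through 13 and 12 to 11 by removing the C7=C8 double bond (C8–Br, then C8–H). The diene is kept out of the early steps. Because C5 is quaternary, only C8 can be brominated and only one diene can form.

11 is traced through 9 to 7 by cutting C2–C3, a one-carbon homologation. The sigmatropic step delivers the acid one carbon short. The migrating C4 must keep its configuration.

7 is cut at C4–C5 to 4. A [3,3] shift turns the single carbinol centre into the quaternary C5 and sets C4 through the enolate geometry. The demand is an (E)-ketene acetal and a chair transition state.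

4 is cut at the ester C–O bond to 2 and 3, and 2 at the carbinol C–H bond to 1. Both are commercial and the only asymmetric reagent of the route is used here.

## Other disconnections considered

Alternative 1: The cut is the C5–C6 bond, with C3–C8 closed in its place. The forward step would be an anionic oxy-Cope rearrangement of the bridged vinyl carbinol A2 (KH, 18-crown-6). This [3,3] shift joins C6 to C5, breaks C3–C8 and would deliver the cis-decalin A1 with a C8 ketone, a C9 ketal, a C2 silyl ether and a C3=C4 alkene.
- In its favour: one concerted step would fix the cis ring fusion and the quaternary C5. C8 and C9 arrive oxygenated at the carbonyl level, so both carbinols could later be set by hydride delivery from the convex face. On this point the alternative is better than the chosen plan, which must bring oxygen to the concave face of a finished cis-decalin.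
- Against it here: A1 has neither the C4 methyl group nor the C7 substituent. The isopropenyl group would have to be attached α to the C8 ketone, the C2 oxygen and the C3=C4 bond reworked into the C2 ketone and the 4β-methyl centre, and A2 would be racemic unless the chemistry before it is made asymmetric.
- Comparison: in structure it solves the ring B oxygens and leaves ring A open, the reverse of the chosen plan. In mechanism both key steps are stereospecific and of equal standing. In step economy the adjustments after A1 would probably make it the longer route.

Alternative 2: The cut runs through C5–C10 and C6–C7. An intramolecular Diels–Alder reaction of the achiral trienone A4 under a chiral oxazaborolidinium triflimide would give the octalin A3. In A4 the (E,E)-1-acetoxydiene (C7 to C10) and the isopropenyl ketone (C5=C6, carbonyl at C4) are tied through C1 to C3.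
- In its favour: both rings, C5, C10 and C7 would arise in one catalytic enantioselective step from a chain without a stereocentre. In ring-forming economy this is better than the chosen plan, which spends nine steps before its ring closure.
- Against it here: C4 arrives as a ketone and must become the 4β-methyl centre. The C7 acetate must be exchanged for the isopropenyl group with control of configuration, and an anti SN2′ displacement would move the double bond. The reactivity, the endo/exo preference and the enantiocontrol of this diene with a 1,1-disubstituted dienophile are open.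
- Equal point: the C8=C9 bond of A3 poses the same concave-face oxygenation problem as 21.
- Comparison: in structure the core comes earlier but with the wrong groups at C4 and C7. In mechanism a catalyst-controlled cycloaddition stands against a tether-controlled carbenoid addition. In step economy the saving in ring construction would be largely used up by the later exchanges, so the totals should be similar.

Alternative 3: The cut is the C7–C8 bond. A carbonyl-ene closure of ring B (Me2AlCl) would give A5: the C8 aldehyde of A6 is attacked by the prenyl alkene on C5 while an allylic methyl hydrogen moves to oxygen.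
- In its favour: the closing step would create C7, C8 and the isopropenyl group together, with the C2 ketone already present. The two oxygens emerge differentiated (C8 free, C9 silylated), so the acylations need no selectivity and no oxygen has to be brought onto a concave face. For the end game this is better than the chosen plan.
- Against it here: A6 must already carry C4, the quaternary C5 with its prenyl group, C10 and the C9 carbinol next to an epimerisable α-silyloxy aldehyde. The ene closure competes with Prins-type pathways and with Lewis-acid binding to the ketone, and its transition state must put C7 β and the C8 oxygen α.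
- Comparison: in structure the difficulty moves from ring B oxidation to the assembly of a tetrasubstituted cyclohexanone. In mechanism the stereocontrol is less rigid than in the tethered carbenoid addition and the anti SN2′ opening. In step economy the end game is shorter and the way to A6 probably longer, so about equal overall.

Key step: step 10

Remark on the chemistry: positions follow eremophilane numbering (ring A: C1 to C5 and C10; ring B: C5 to C10; C11 to C13 the isopropenyl group); β is the face of the C5 methyl group and α the opposite face.
Remark on the chemistry: (R)-2-methylbutanoic acid (27) is taken as a fifth commercial starting material.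
Remark on the chemistry: the stereodescriptors of 16 and 18 were checked against the target at C4, C5 and C10 and need no correction.
Remark on the chemistry: in the cis-fused ketone 21 the α face of C8=C9 is the concave face under ring A, so an external reagent such as OsO4 should add on the β face and would also attack the isopropenyl group; the α oxygens are therefore delivered from the C2 carbonyl group (steps 12 and 13).

Step 1
Reactants: 1 3-methylcyclohex-2-en-1-one
Product: 2 (1R)-3-methylcyclohex-2-en-1-ol
Conditions: (S)-2-methyl-CBS-oxazaborolidine (10 mol %), catecholborane, toluene, −78 °C; then aq. NaOH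
Reagents that add atoms: none
Why: Corey–Bakshi–Shibata reduction; the catalyst holds the carbonyl with the larger alkenyl arm away from it and delivers hydride 1,2 to one face, which should give the (R)-alcohol, the centre later relayed to C5.

Step 2
Reactants: 2 (1R)-3-methylcyclohex-2-en-1-ol; 3 propanoyl chloride
Product: 4 (1R)-3-methylcyclohex-2-en-1-yl propanoate
Conditions: pyridine, DMAP (cat.), CH2Cl2, 0 °C
Reagents that add atoms: none
Why: Nucleophile-catalysed O-acylation of a secondary allylic alcohol; no stereocentre is touched.

Step 3
Reactants: 4 (1R)-3-methylcyclohex-2-en-1-yl propanoate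
Product: 7 (2R)-2-[(1S)-1-methylcyclohex-2-en-1-yl]propanoic acid, via silyl ketene acetal 5 (not isolated), via trimethylsilyl ester 6 (not isolated)
Conditions: LiN(i-Pr)2, THF, −78 °C; Me3SiCl–Et3N, −78 → 60 °C; then 1 M HCl
Reagents that add atoms: none
Why: Ireland–Claisen rearrangement; enolisation without a polar cosolvent should give the (E)-silyl ketene acetal, which rearranges suprafacially through a chair with the ring carbons axial. The carbinol centre is thereby transferred to the quaternary C5, and the axial methyl group of the ketene acetal sets C4 so that the two methyl groups end cis on ring A.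

Step 4
Reactants: 7 (2R)-2-[(1S)-1-methylcyclohex-2-en-1-yl]propanoic acid
Product: 9 (3R)-1-diazo-3-[(1S)-1-methylcyclohex-2-en-1-yl]butan-2-one, via acid chloride 8 (not isolated)
Conditions: (COCl)2, DMF (cat.), CH2Cl2, 0 °C → rt; then Me3SiCHN2, MeCN–THF, 0 °C → rt
Reagents that add atoms: (trimethylsilyl)diazomethane, C[Si](C)(C)C=[N+]=[N-]
Why: First half of an Arndt–Eistert homologation; the acid chloride acylates the silyl diazoalkane and chloride removes the silyl group from carbon. No base is present, so the α-centre C4 is not enolised.

Step 5
Reactants: 9 (3R)-1-diazo-3-[(1S)-1-methylcyclohex-2-en-1-yl]butan-2-one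
Product: 11 methyl (3S)-3-[(1R)-1-methylcyclohex-2-en-1-yl]butanoate, via ketene 10 (not isolated)
Conditions: PhCO2Ag (10 mol %), Et3N, MeOH, rt, dark
Reagents that add atoms: methanol, CO
Why: Wolff rearrangement; the 1,2-shift moves C4 with retention and methanol traps the ketene, so C3 is inserted without touching C4 or C5.

Step 6
Reactants: 11 methyl (3S)-3-[(1R)-1-methylcyclohex-2-en-1-yl]butanoate
Product: 12 methyl (3S)-3-[(1R)-4-bromo-1-methylcyclohex-2-en-1-yl]butanoate
Conditions: N-bromosuccinimide, AIBN (cat.), PhCF3, 80 °C
Reagents that add atoms: N-bromosuccinimide, O=C1CCC(=O)N1Br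
Why: Wohl–Ziegler bromination; the only allylic C–H bonds are at C8 because the other allylic position is the quaternary C5, and both allylic bromide isomers lead to the same diene.

Step 7
Reactants: 12 methyl (3S)-3-[(1R)-4-bromo-1-methylcyclohex-2-en-1-yl]butanoate
Product: 13 methyl (3S)-3-[(1R)-1-methylcyclohexa-2,4-dien-1-yl]butanoate
Conditions: DBU, toluene, 90 °C
Reagents that add atoms: none
Why: Base-induced elimination of HBr (E2, or 1,4-elimination from the allylic isomer); with C5 quaternary only the ring 1,3-diene can form and it cannot aromatise. The temperature stays well below that of [1,5]-hydrogen shifts, which would scramble C5.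

Step 8
Reactants: 13 methyl (3S)-3-[(1R)-1-methylcyclohexa-2,4-dien-1-yl]butanoate
Product: 14 (3S)-3-[(1R)-1-methylcyclohexa-2,4-dien-1-yl]butanoic acid
Conditions: LiOH, THF–H2O, rt; then cold 1 M HCl
Reagents that add atoms: lithium hydroxide, [Li+].[OH-]
Why: Saponification; C4 is β to the carboxyl group and cannot epimerise, and the diene is inert to hydroxide.

Step 9
Reactants: 14 (3S)-3-[(1R)-1-methylcyclohexa-2,4-dien-1-yl]butanoic acid
Product: 16 (4S)-1-diazo-4-[(1R)-1-methylcyclohexa-2,4-dien-1-yl]pentan-2-one, via mixed anhydride 15 (not isolated)
Conditions: ClCO2Et, Et3N, THF, −15 °C; then Me3SiCHN2, MeCN, 0 °C → rt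
Reagents that add atoms: (trimethylsilyl)diazomethane, C[Si](C)(C)C=[N+]=[N-]
Why: Acylation of the silyl diazoalkane by a mixed carbonic anhydride; the conditions are close to neutral and spare the acid-sensitive diene, and the silyl reagent replaces diazomethane. The product is the terminal α-diazoketone that carries C1.

Step 10
Reactants: 16 (4S)-1-diazo-4-[(1R)-1-methylcyclohexa-2,4-dien-1-yl]pentan-2-one
Product: 18 1α,9α-cyclo-11,12,13-trinor-10βH-eremophil-7-en-2-one, via copper carbenoid 17 (not isolated)
Conditions: Cu(acac)2 (5 mol %), ClCH2CH2Cl, 80 °C, slow addition of 16 at high dilution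
Reagents that add atoms: none
Why: The copper salt, reduced in the flask to the active monovalent copper species, takes N2 from the diazoketone and forms the electrophilic carbenoid 17. This adds to the nearer double bond C9=C10 in a concerted, asynchronous [2+1] step, C1–C10 forming ahead of C1–C9. The closest known reaction type is the copper- or rhodium-catalysed intramolecular cyclopropanation of alkenes and 1,3-dienes by α-diazoketones. Ring A closes in the 6-exo sense onto C10 as the six-membered ring of a bicyclo[4.1.0]heptan-2-one, and the three-membered ring closes by collapse onto C9; both fusions must be cis. C10 is controlled by C5, because the tether reaches only the diene face that carries the C4 chain, so H10 ends cis to the C5 methyl group; C1 and C9 follow from the cis fusion (H1, H9 and H10 on one face). The step needs cyclopropanation to win over C–H insertion and carbene dimerisation, C9=C10 to win over C7=C8, and one diene face. Copper instead of rhodium, slow addition, the quaternary C5 (no C–H bond placed for five-ring insertion) and the short tether, which leaves C7=C8 out of reach, are to secure this.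

Step 11
Reactants: 18 1α,9α-cyclo-11,12,13-trinor-10βH-eremophil-7-en-2-one; 19 isopropenylmagnesium bromide
Product: 21 10βH-eremophila-8,11-dien-2-one, via silyl enol ether 20 (not isolated)
Conditions: 19 (2.2 equiv), CuBr·SMe2 (1.1 equiv), THF–Me2S, −40 °C; then 18, Me3SiCl, −78 → −20 °C; then 1 M HCl
Reagents that add atoms: none
Why: Homoconjugate SN2′ (1,7) addition of an organocuprate to a vinylcyclopropyl ketone; the strained external C1–C9 bond overlaps with both the carbonyl and the vinyl π systems, and the cuprate attacks C7 anti to it, on the β face. The enolate is trapped as the silyl enol ether and hydrolysed, so C7 is set by the cyclopropane and C10 keeps its β hydrogen.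

Step 12
Reactants: 21 10βH-eremophila-8,11-dien-2-one
Product: 23 8α,9α-epoxy-10βH-eremophil-11-en-2-one, via dioxirane 22 (not isolated)
Conditions: Oxone (2KHSO5·KHSO4·K2SO4), NaHCO3, MeCN–aq. Na2EDTA (pH 7.5–8), 0 °C → rt, 5 mM
Reagents that add atoms: potassium peroxymonosulfate, [K+].[O-]S(=O)(=O)OO
Why: Proposed new method: peroxymonosulfate should turn the C2 ketone into a spiro dioxirane whose axial oxygen lies 1,3-diaxial to C9 under ring A and can pass to the α face of C8=C9 within the molecule, a face no external oxidant reaches, while no free electrophilic oxidant is present to attack the isopropenyl group; the closest known reaction types are ketone-catalysed dioxirane epoxidation with Oxone and intramolecular C–H oxidation by dioxiranes made in situ.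

Step 13
Reactants: 23 8α,9α-epoxy-10βH-eremophil-11-en-2-one
Product: 25 8α,9α-(carbonyldioxy)-10βH-eremophil-11-en-2-one, via bromo alkoxide 24 (not isolated)
Conditions: CO2 (10 bar), n-Bu4NBr (0.2 equiv), DMF, 90 °C
Reagents that add atoms: carbon dioxide, O=C=O
Why: Halide-catalysed coupling of an epoxide with CO2; bromide opens the epoxide trans-diaxially at C8 from the open β face, the C9 alkoxide is carboxylated, and the carbonate oxygen displaces bromide at C8 from the α side. Two inversions at C8 give the cis-fused carbonate with both oxygens α, and the C9–O bond is never broken.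

Step 14
Reactants: 25 8α,9α-(carbonyldioxy)-10βH-eremophil-11-en-2-one
Product: 26 8α,9α-dihydroxy-10βH-eremophil-11-en-2-one
Conditions: K2CO3 (cat.), MeOH, rt
Reagents that add atoms: none
Why: Transesterification of the cyclic carbonate with methanol; it is mild enough to leave the ketone, both alkenes and all stereocentres as they are.

Step 15
Reactants: 26 8α,9α-dihydroxy-10βH-eremophil-11-en-2-one; 27 (2R)-2-methylbutanoic acid
Product: 28 9α-hydroxy-8α-[(2R)-2-methylbutanoyloxy]-10βH-eremophil-11-en-2-one
Conditions: 27 (1.05 equiv), i-PrN=C=N-i-Pr, DMAP (cat.), CH2Cl2, 0 °C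
Reagents that add atoms: none
Why: Steglich esterification; the equatorial C8 hydroxyl is far more accessible than the axial C9 hydroxyl under ring A, so one equivalent of acid should acylate C8 only. Carbodiimide activation avoids the ketene pathway that could racemise 27.

Step 16
Reactants: 28 9α-hydroxy-8α-[(2R)-2-methylbutanoyloxy]-10βH-eremophil-11-en-2-one; 29 tiglic acid
Product: 31 (4S,5R,7R,8R,9S,10S)-8-[(2R)-2-methylbutanoyloxy]-9-[(E)-2-methylbut-2-enoyloxy]eremophil-11-en-2-one, via mixed anhydride 30 (not isolated)
Conditions: 29, 2,4,6-Cl3C6H2COCl, Et3N, toluene, rt; then 28, DMAP, toluene, 60 °C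
Reagents that add atoms: none
Why: Yamaguchi esterification; the mixed anhydride and DMAP give a reactive acylpyridinium for the hindered axial C9 hydroxyl. The (E)-geometry of the tiglate is the stable one, and migration of the C8 ester to C9 would be uphill.

## Compound list

1 | 3-methylcyclohex-2-en-1-one | CC1=CC(=O)CCC1 | starting material
2 | (1R)-3-methylcyclohex-2-en-1-ol | O[C@H]1C=C(C)CCC1 | intermediate
3 | propanoyl chloride | CCC(=O)Cl | starting material
4 | (1R)-3-methylcyclohex-2-en-1-yl propanoate | CCC(=O)O[C@H]1C=C(C)CCC1 | intermediate
5 | (E)-trimethylsilyl ketene acetal of 4 (methyl cis to the cyclohexenyloxy group; not isolated) | C/C=C(\O[C@H]1C=C(C)CCC1)O[Si](C)(C)C | intermediate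
6 | trimethylsilyl (2R)-2-[(1S)-1-methylcyclohex-2-en-1-yl]propanoate (not isolated) | C[Si](C)(C)OC(=O)[C@H](C)[C@@]1(C)CCCC=C1 | intermediate
7 | (2R)-2-[(1S)-1-methylcyclohex-2-en-1-yl]propanoic acid | OC(=O)[C@H](C)[C@@]1(C)CCCC=C1 | intermediate
8 | (2R)-2-[(1S)-1-methylcyclohex-2-en-1-yl]propanoyl chloride (not isolated) | ClC(=O)[C@H](C)[C@@]1(C)CCCC=C1 | intermediate
9 | (3R)-1-diazo-3-[(1S)-1-methylcyclohex-2-en-1-yl]butan-2-one | [N-]=[N+]=CC(=O)[C@H](C)[C@@]1(C)CCCC=C1 | intermediate
10 | ketene 3-(1-methylcyclohex-2-en-1-yl)but-1-en-1-one with both centres as in 9 (not isolated) | O=C=C[C@H](C)[C@@]1(C)CCCC=C1 | intermediate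
11 | methyl (3S)-3-[(1R)-1-methylcyclohex-2-en-1-yl]butanoate | COC(=O)C[C@H](C)[C@@]1(C)CCCC=C1 | intermediate
12 | methyl (3S)-3-[(1R)-4-bromo-1-methylcyclohex-2-en-1-yl]butanoate (both epimers at the C–Br carbon; allylic isomer may be present) | COC(=O)C[C@H](C)[C@@]1(C)CCC(Br)C=C1 | intermediate
13 | methyl (3S)-3-[(1R)-1-methylcyclohexa-2,4-dien-1-yl]butanoate | COC(=O)C[C@H](C)[C@@]1(C)CC=CC=C1 | intermediate
14 | (3S)-3-[(1R)-1-methylcyclohexa-2,4-dien-1-yl]butanoic acid | OC(=O)C[C@H](C)[C@@]1(C)CC=CC=C1 | intermediate
15 | ethoxycarbonyl mixed anhydride of 14 (not isolated) | CCOC(=O)OC(=O)C[C@H](C)[C@@]1(C)CC=CC=C1 | intermediate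
16 | (4S)-1-diazo-4-[(1R)-1-methylcyclohexa-2,4-dien-1-yl]pentan-2-one | [N-]=[N+]=CC(=O)C[C@H](C)[C@@]1(C)CC=CC=C1 | intermediate
17 | copper carbenoid from 16 (ligands on copper omitted; not isolated) | [Cu]=CC(=O)C[C@H](C)[C@@]1(C)CC=CC=C1 | intermediate
18 | 1α,9α-cyclo-11,12,13-trinor-10βH-eremophil-7-en-2-one (4β,5β-dimethyl; cyclopropane C1–C9–C10 on the α face; H1, H9 and H10 β) | C1=C[C@@H]2[C@H]3[C@@H]2C(=O)C[C@H](C)[C@@]3(C)C1 | intermediate
19 | isopropenylmagnesium bromide | C=C(C)[Mg]Br | starting material
20 | 2-trimethylsilyloxy-10βH-eremophila-1,8,11-triene (silyl enol ether of 21; not isolated) | C=C(C)[C@H]1C[C@@]2(C)[C@H](C=C(O[Si](C)(C)C)C[C@@H]2C)C=C1 | intermediate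
21 | 10βH-eremophila-8,11-dien-2-one (4β,5β-dimethyl, 7β-isopropenyl, cis-fused) | C=C(C)[C@H]1C[C@@]2(C)[C@H](CC(=O)C[C@@H]2C)C=C1 | intermediate
22 | spiro dioxirane at C2 of 21 (not isolated) | C=C(C)[C@H]1C[C@@]2(C)[C@H](CC3(OO3)C[C@@H]2C)C=C1 | intermediate
23 | 8α,9α-epoxy-10βH-eremophil-11-en-2-one | C=C(C)[C@H]1C[C@@]2(C)[C@H](CC(=O)C[C@@H]2C)[C@@H]3O[C@H]13 | intermediate
24 | tetrabutylammonium 8β-bromo-2-oxo-10βH-eremophil-11-en-9α-olate (not isolated) | C=C(C)[C@H]1C[C@@]2(C)[C@H](CC(=O)C[C@@H]2C)[C@H]([O-])[C@H]1Br.CCCC[N+](CCCC)(CCCC)CCCC | intermediate
25 | 8α,9α-(carbonyldioxy)-10βH-eremophil-11-en-2-one (cis-fused cyclic carbonate) | C=C(C)[C@H]1C[C@@]2(C)[C@H](CC(=O)C[C@@H]2C)[C@@H]3OC(=O)O[C@H]13 | intermediate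
26 | 8α,9α-dihydroxy-10βH-eremophil-11-en-2-one | C=C(C)[C@H]1C[C@@]2(C)[C@H](CC(=O)C[C@@H]2C)[C@H](O)[C@@H]1O | intermediate
27 | (2R)-2-methylbutanoic acid | CC[C@@H](C)C(=O)O | starting material
28 | 9α-hydroxy-8α-[(2R)-2-methylbutanoyloxy]-10βH-eremophil-11-en-2-one | C=C(C)[C@H]1C[C@@]2(C)[C@H](CC(=O)C[C@@H]2C)[C@H](O)[C@@H]1OC(=O)[C@H](C)CC | intermediate
29 | tiglic acid, (E)-2-methylbut-2-enoic acid | C/C=C(\C)C(=O)O | starting material
30 | (E)-2-methylbut-2-enoic 2,4,6-trichlorobenzoic anhydride (not isolated) | C/C=C(\C)C(=O)OC(=O)c1c(Cl)cc(Cl)cc1Cl | intermediate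
31 | (4S,5R,7R,8R,9S,10S)-8-[(2R)-2-methylbutanoyloxy]-9-[(E)-2-methylbut-2-enoyloxy]eremophil-11-en-2-one (CNP0312791.1) | C=C(C)[C@H]1C[C@@]2(C)[C@H](CC(=O)C[C@@H]2C)[C@H](OC(=O)/C(C)=C/C)[C@@H]1OC(=O)[C@H](C)CC | target

## Step count and least certain steps

Total step count: 16. Longest linear sequence: 16 steps, from 1 to 31. The acyl donors 3, 27 and 29 and the Grignard reagent 19 are used as bought.

Step 12 (proposed new method). Most likely to go wrong: dioxirane formation from an unactivated ring ketone may be slow, so that Baeyer–Villiger oxidation of the ketone or bimolecular oxygen transfer to the isopropenyl group takes over. The fallback uses known chemistry, sets out from 21 and comes back at 23. 21 would be reduced with LiBH(s-Bu)3, which must attack equatorially because the axial C9 branch blocks the other side, to the axial 2α-hydroxy-10βH-eremophila-8,11-diene F1. Hydroxyl-directed epoxidation with VO(acac)2 and t-BuOOH would then deliver oxygen to the α face of C8=C9 only and give the epoxy alcohol F2, and Dess–Martin oxidation of F2 would return 23.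

Step 10 (key step). Most likely to go wrong: carbene dimerisation, insertion into the allylic C6–H bonds or addition to the distal double bond if the tether control is weaker than assumed, and loss of the diazoketone through acid traces. The fallback sets out from 13 and comes back at 18. 13 would be reduced with i-Bu2AlH at −78 °C to (3S)-3-[(1R)-1-methylcyclohexa-2,4-dien-1-yl]butanal F3, and Ohira–Bestmann alkynylation would give the enyne (1R)-1-methyl-1-[(2S)-pent-4-yn-2-yl]cyclohexa-2,4-diene F4. Gold-catalysed oxidation of the terminal alkyne ((Ph3P)AuNTf2, 8-methylquinoline N-oxide) would generate the same α-oxo carbenoid without a diazo compound and close 18.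

Step 11. Most likely to go wrong: the singly activated cyclopropane may be too poor an electrophile, so that the reagent adds 1,2 to the ketone or does not react; attack at C9 is a lesser risk. The fallback sets out from 14 and comes back at 21. 14 would be converted through its acyl imidazolide and Mg(O2CCH2CO2CH2CH=CH2)2 into the allyl β-keto ester F5, and diazo transfer (4-acetamidobenzenesulfonyl azide, Et3N) would give the diazo keto ester F6. Cyclopropanation of F6 with Cu(acac)2 or Rh2(OAc)4 would give the doubly activated tricyclic keto ester F7, which cuprates open readily in the SN2′ sense to the ring-opened keto ester F8. Pd(PPh3)4 and morpholine would then remove the allyl ester with decarboxylation to 21.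

Step 13. Most likely to go wrong: slow opening of the hindered internal epoxide, giving way at 90 °C to rearrangement to a ketone or elimination to an allylic alcohol. The fallback sets out from 23 and comes back at 26. LiBr in acetic acid would open 23 to the trans-diaxial 8β-bromo-9α-hydroxy bromohydrin F9. Acid-catalysed acetylation (Ac2O, Sc(OTf)3) would give the bromo acetate F10. AgOAc in wet acetic acid would then displace bromide through the neighbouring acetate (Woodward-type acetoxonium on the α face) and give the cis-diol monoacetate F11, which K2CO3 in methanol would convert into 26.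

Step 3. Most likely to go wrong: leakage through the boat transition state, which cyclohexenyl esters are prone to, or incomplete (E)-selectivity in the enolisation; both would erode the configuration at C4, while the transfer to C5 is not at risk. The fallback sets out from 2 and comes back at 7. 2 would be acetylated to (1R)-3-methylcyclohex-2-en-1-yl acetate F12, whose Ireland–Claisen rearrangement has only C5 to control and gives 2-[(1R)-1-methylcyclohex-2-en-1-yl]acetic acid F13. F13 would be attached to (4R)-4-benzyl-1,3-oxazolidin-2-one to give the imide F14. Evans alkylation (NaN(SiMe3)2, MeI) would set C4 under auxiliary control in the methylated imide F15, and LiOH/H2O2 would release 7.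

Step 16. Most likely to go wrong: acylation of the axial, shielded C9 hydroxyl, which may also be held as a hemiketal with the C2 ketone, may be so slow that forcing conditions bring on acyl migration from C8. The fallback sets out from 28 and comes back at 31. 28 would be esterified with 2-(diethoxyphosphoryl)propanoic acid and dicyclohexylcarbodiimide, which acylates hindered alcohols through the ketene, to the 9-O-[2-(diethoxyphosphoryl)propanoyl] ester F16. A Horner–Wadsworth–Emmons reaction of F16 with acetaldehyde (LiCl, DBU) would then build the (E)-2-methylbut-2-enoate in place and give 31.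

## Further compounds

F1 | step 12 | 2α-hydroxy-10βH-eremophila-8,11-diene | C=C(C)[C@H]1C[C@@]2(C)[C@H](C[C@@H](O)C[C@@H]2C)C=C1
F2 | step 12 | 8α,9α-epoxy-10βH-eremophil-11-en-2α-ol | C=C(C)[C@H]1C[C@@]2(C)[C@H](C[C@@H](O)C[C@@H]2C)[C@@H]3O[C@H]13
F3 | step 10 | (3S)-3-[(1R)-1-methylcyclohexa-2,4-dien-1-yl]butanal | O=CC[C@H](C)[C@@]1(C)CC=CC=C1
F4 | step 10 | (1R)-1-methyl-1-[(2S)-pent-4-yn-2-yl]cyclohexa-2,4-diene | C#CC[C@H](C)[C@@]1(C)CC=CC=C1
F5 | step 11 | allyl (5S)-5-[(1R)-1-methylcyclohexa-2,4-dien-1-yl]-3-oxohexanoate | C=CCOC(=O)CC(=O)C[C@H](C)[C@@]1(C)CC=CC=C1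
F6 | step 11 | allyl (5S)-2-diazo-5-[(1R)-1-methylcyclohexa-2,4-dien-1-yl]-3-oxohexanoate | C=CCOC(=O)C(=[N+]=[N-])C(=O)C[C@H](C)[C@@]1(C)CC=CC=C1
F7 | step 11 | 1-allyloxycarbonyl derivative of 18 (ester on C1, exo on the cyclopropane) | C1=C[C@@H]2[C@H]3[C@]2(C(=O)OCC=C)C(=O)C[C@H](C)[C@@]3(C)C1
F8 | step 11 | 1-allyloxycarbonyl derivative of 21 (C1 epimers) | C=C(C)[C@H]1C[C@@]2(C)[C@H](C(C(=O)OCC=C)C(=O)C[C@@H]2C)C=C1
F9 | step 13 | 8β-bromo-9α-hydroxy-10βH-eremophil-11-en-2-one | C=C(C)[C@H]1C[C@@]2(C)[C@H](CC(=O)C[C@@H]2C)[C@H](O)[C@H]1Br
F10 | step 13 | 9α-acetoxy-8β-bromo-10βH-eremophil-11-en-2-one | C=C(C)[C@H]1C[C@@]2(C)[C@H](CC(=O)C[C@@H]2C)[C@H](OC(C)=O)[C@H]1Br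
F11 | step 13 | 9α-acetoxy-8α-hydroxy-10βH-eremophil-11-en-2-one (the 8-acetate may accompany it) | C=C(C)[C@H]1C[C@@]2(C)[C@H](CC(=O)C[C@@H]2C)[C@H](OC(C)=O)[C@@H]1O
F12 | step 3 | (1R)-3-methylcyclohex-2-en-1-yl acetate | CC(=O)O[C@H]1C=C(C)CCC1
F13 | step 3 | 2-[(1R)-1-methylcyclohex-2-en-1-yl]acetic acid | OC(=O)C[C@@]1(C)CCCC=C1
F14 | step 3 | (4R)-4-benzyl-3-{2-[(1R)-1-methylcyclohex-2-en-1-yl]acetyl}-1,3-oxazolidin-2-one | O=C(C[C@@]1(C)CCCC=C1)N1[C@H](Cc2ccccc2)COC1=O
F15 | step 3 | (4R)-4-benzyl-3-{(2R)-2-[(1S)-1-methylcyclohex-2-en-1-yl]propanoyl}-1,3-oxazolidin-2-one | O=C([C@H](C)[C@@]1(C)CCCC=C1)N1[C@H](Cc2ccccc2)COC1=O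
F16 | step 16 | 9-O-[2-(diethoxyphosphoryl)propanoyl] derivative of 28 | C=C(C)[C@H]1C[C@@]2(C)[C@H](CC(=O)C[C@@H]2C)[C@H](OC(=O)C(C)P(=O)(OCC)OCC)[C@@H]1OC(=O)[C@H](C)CC
A1 | alternative 1 | cis-decalin with C8 ketone, C9 dimethyl ketal, C2 silyl ether and C3=C4 alkene | C1C[C@@]2(C)[C@H](C[C@H](O[Si](C)(C)C(C)(C)C)C=C2)C(OC)(OC)C1=O
A2 | alternative 1 | 2-vinylbicyclo[2.2.2]oct-5-en-2-ol precursor of A1 (3,3-dimethoxy, methyl on the ring alkene, silyl ether on the saturated bridge) | C=C[C@]1(O)C(OC)(OC)[C@H]2C[C@H](O[Si](C)(C)C(C)(C)C)[C@@H]1C=C2C
A3 | alternative 2 | cis-fused octalin with C4 ketone, C2 dioxolane, C8=C9 alkene and C7 acetate | CC(=O)O[C@@H]1C[C@@]2(C)[C@H](CC3(OCCO3)CC2=O)C=C1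
A4 | alternative 2 | acyclic (E,E)-acetoxydiene isopropenyl ketone with C2 dioxolane | CC(=O)O/C=C/C=C/CC1(CC(=O)C(C)=C)OCCO1
A5 | alternative 3 | 8-hydroxy-9-silyloxy eremophilane ketone with the C7 isopropenyl group | C=C(C)[C@H]1C[C@@]2(C)[C@H](CC(=O)C[C@@H]2C)[C@H](O[Si](C)(C)C(C)(C)C)[C@@H]1O
A6 | alternative 3 | ring A ketone with C5 prenyl group and C9 silyloxy C8 aldehyde side chain on C10 | CC(C)=CC[C@@]1(C)[C@H](CC(=O)C[C@@H]1C)[C@H](O[Si](C)(C)C(C)(C)C)C=O
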